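At early times in the gamma run, product passed starting material within 0.833 h, 51.4 % against 46.0 %. From 2.50 h to 10.0 h the ratio of the two read 1.31 and then 1.32, while their sum fell from 94.6 % to 81.9 %, so part of what was charged was leaking elsewhere. I divided the last ratio by the free partner, taken as charge minus product, and called the result the binding quotient, c(product)/(c(starting material)·c(partner)). It read 0.764 L mol⁻¹.

| setting | gamma | flask |
|---|---|---|
| starting material | 0.80 M | 0.80 M |
| partner | 2.1 M | 1.04 M |
| remark | run made earlier |  |
| time |  | 2.0 d |

gamma run (percent of the starting material charged)

| time / h | product / % | starting material / % |
|---|---|---|
| 0.833 | 51.4 | 46.0 |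
| 1.33 | 52.5 | 43.1 |
| 2.50 | 53.6 | 41.0 |
| 5.00 | 51.4 | 37.2 |
| 10.0 | 46.6 | 35.3 |

(each reading ± 1 percentage point)

- the numbers in the tables scatter with a standard deviation of 1 percentage point

- amount of product in the flask at 2.0 d, in percent of the starting material charged
- amount of starting material in the flask at 2.0 d, in percent of the starting material charged

In the new flask starting material is the limiting reagent, and its balance reads: charge = c(starting material) + c(product) + leaked. I assumed that the leaked part holds no partner. One extreme version has no leak: the quotient then gives 36.4 % product and a ratio of 0.572. In the other the product has drained into the leak, so partner stands at its full charge and the ratio is 0.795. On my assumption the new flask should lie between the two, since partner freed from product raises the ratio. The forecast said 20 % product and 39 % starting material, a ratio of 0.513, below my window; unlike me it let the lost part keep its partner, and it warned, “The loss route is unknown”.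

The flask gave 18.2 % product and 27.4 % starting material.

    starting material + partner ⇌ product (K = 0.740 L mol⁻¹, k = 1.10 L mol⁻¹ h⁻¹)
    starting material ⇌ dormant form (K = 2.70, k = 0.0440 h⁻¹)

That ratio, 0.664, lies inside the window, and the dormant form held 54.4 %. With 86 % of the partner free at the end, the quotient gives 0.684. The neighbouring flask, charged with 0.26 M of partner, kept 85 % of it free, so the same quotient gives 0.169. That flask held 4.95 % product beside 30.2 % starting material, a ratio of 0.164.

The earlier runs and the new flask come from a simulation on assumed constants; scatter was added.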